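With the units lettered A (catechin end) to D, the tetramer is cut at C4–C4a of unit B, so the pyran ring of B is the last ring made. One operation, a BF3-triggered 6-endo opening of a trans-epoxide by an aryl ether, closes that ring, sets C4 of B and unites the A half with the C–D half. It exploits the fact that C6 of B is para to O1 on the benzo ring of B: a phenol bearing unit A between two benzyloxy groups has two equivalent ortho carbons, so only the 4→6 linkage can form. The precursor is the threo aryl ether of a trans-epoxy alcohol whose oxirane sits on C8 of unit C.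

Key step: step 16

Remark: 3',4'-bis(benzyloxy)acetophenone 9 is taken as a purchasable compound; 4β means the face opposite the 2-aryl group and 4α the same face as it, and erythro/threo refer to the carbinol oxygen and the oxirane oxygen being anti/syn in the zigzag drawing of the three-carbon chain.

Step 1
Reactants: 1 (−)-epicatechin
Product: 3 3,5,7,3',4'-penta-O-benzyl-(−)-epicatechin, via tetra-O-benzylepicatechin 2 (not isolated)
Conditions: BnBr, K2CO3, DMF, 0 °C → rt; then NaH, BnBr, 0 °C → rt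
Reagents that add atoms: benzyl bromide BrCc1ccccc1
Why: Carbonate-mediated O-alkylation of the four phenols and then Williamson etherification of the C3 hydroxyl with NaH in the same flask should give the pentabenzyl ether; no bond to C2 or C3 is broken, so the 2R,3R centres are carried through, and the mild first stage avoids base-induced epimerisation at C2 of the free catechol.

Step 2
Reactants: 3 3,5,7,3',4'-penta-O-benzyl-(−)-epicatechin
Product: 4 4β-(2-ethoxyethoxy)-penta-O-benzylepicatechin
Conditions: DDQ, 2-ethoxyethanol, CH2Cl2, rt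
Reagents that add atoms: 2-ethoxyethanol CCOCCO
Why: DDQ abstracts hydride from the C4 methylene activated by the 5,7-dioxygenated benzo ring (benzylic oxidation) and the cation is trapped by the alcohol on the face anti to the 2-aryl and 3-benzyloxy groups, which should give the 4β ether; this centre serves only as a leaving group.

Step 3
Reactants: 4 4β-(2-ethoxyethoxy)-penta-O-benzylepicatechin
Product: 5 8-bromo-4β-(2-ethoxyethoxy)-penta-O-benzylepicatechin
Conditions: NBS, CH2Cl2, −78 → 0 °C
Reagents that add atoms: N-bromosuccinimide O=C1CCC(=O)N1Br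
Why: Electrophilic aromatic bromination is expected at C8, flanked by O1 and one benzyloxy group, and not at C6, which is crowded by two benzyloxy groups; the bromine caps C8 against self-condensation in step 4 and later becomes the handle for the side chain.

Step 4
Reactants: 5 8-bromo-4β-(2-ethoxyethoxy)-penta-O-benzylepicatechin; 3 3,5,7,3',4'-penta-O-benzyl-(−)-epicatechin (3 equiv, excess recovered)
Product: 6 C–D bromide, 8-bromo-penta-O-benzylepicatechin-(4β→8)-penta-O-benzylepicatechin
Conditions: Me3SiOTf (0.1 equiv), CH2Cl2, −78 °C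
Reagents that add atoms: none
Why: The silyl triflate ionises the C4 ether to a benzylic cation stabilised by the ring oxygens, and Friedel–Crafts attack by C8 of 3 from the face anti to the 3-benzyloxy and 2-aryl groups should set the 4β (3,4-trans) interflavan bond of unit C, the usual outcome for epicatechin-type C4 cations.

Step 5
Reactants: 6 C–D bromide
Product: 8 C–D aldehyde (8-formyl analogue of 6), via C8-lithio C–D dimer 7 (not isolated)
Conditions: n-BuLi, THF, −78 °C; DMF, −78 → 0 °C; H2O
Reagents that add atoms: N,N-dimethylformamide CN(C)C=O (formyl group of 8); n-butyllithium [Li]CCCC (lithium of 7 only)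
Why: Bromine–lithium exchange at −78 °C is faster than deprotonation of the benzyl ethers and gives an aryllithium flanked by two oxygens, which DMF formylates (Bouveault-type formylation) once the hemiaminal collapses on work-up.

Step 6
Reactants: 8 C–D aldehyde; 9 3',4'-bis(benzyloxy)acetophenone
Product: 10 C–D chalcone, (E)-1-[3,4-bis(benzyloxy)phenyl]-3-(C8 of unit C)prop-2-en-1-one
Conditions: KOH, EtOH/THF, rt → 40 °C
Reagents that add atoms: none
Why: Claisen–Schmidt condensation of the non-enolisable aldehyde with the methyl ketone enolate and E1cB dehydration should give the conjugated enone, with the E isomer strongly favoured thermodynamically; the benzyl ethers and the interflavan bond are inert to hydroxide.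

Step 7
Reactants: 10 C–D chalcone
Product: 11 C–D epoxy ketone, (2R,3S)-trans-oxirane of 10
Conditions: poly-L-leucine, urea–H2O2, DBU, THF, rt
Reagents that add atoms: hydrogen peroxide OO (used as its urea adduct NC(N)=O.OO)
Why: Juliá–Colonna epoxidation: conjugate addition of hydroperoxide to the enone held at the helical N-terminus of the polypeptide and closure of the enolate should give the trans-epoxy ketone, poly-L-leucine being the antipode that gives the (2R,3S) oxide with chalcones, and the basic medium spares the acid-labile aryl oxirane.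

Step 8
Reactants: 11 C–D epoxy ketone
Product: 12 C–D erythro epoxy alcohol, (1S,2S,3S), trans-oxirane
Conditions: Zn(BH4)2, Et2O/THF, −30 → 0 °C; H2O
Reagents that add atoms: none
Why: Zinc bridges the carbonyl and oxirane oxygens and hydride reaches the chelate from the face opposite the oxirane β-carbon, the established erythro-selective reduction of α,β-epoxy ketones, which should set the carbinol as 1S without touching the epoxide.

Step 9
Reactants: 13 (+)-catechin
Product: 15 3,5,7,3',4'-penta-O-benzyl-(+)-catechin, via tetra-O-benzylcatechin 14 (not isolated)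
Conditions: BnBr, K2CO3, DMF, 0 °C → rt; then NaH, BnBr, 0 °C → rt
Reagents that add atoms: benzyl bromide BrCc1ccccc1
Why: The same phenol O-alkylation and Williamson etherification as in step 1; the 2R,3S centres are not involved.

Step 10
Reactants: 15 3,5,7,3',4'-penta-O-benzyl-(+)-catechin
Product: 16 4β-(2-ethoxyethoxy)-penta-O-benzylcatechin
Conditions: DDQ, 2-ethoxyethanol, CH2Cl2, rt
Reagents that add atoms: 2-ethoxyethanol CCOCCO
Why: The same benzylic oxidation as in step 2; the ether is expected mainly on the face anti to the 2-aryl group, and its configuration is irrelevant because C4 is ionised in step 11.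

Step 11
Reactants: 16 4β-(2-ethoxyethoxy)-penta-O-benzylcatechin; 17 phloroglucinol (5 equiv)
Product: 18 4α-(2,4,6-trihydroxyphenyl)-penta-O-benzylcatechin
Conditions: BF3·OEt2 (0.5 equiv), THF/CH2Cl2, −20 → 0 °C
Reagents that add atoms: none
Why: BF3 ionises the C4 ether and the symmetric, highly nucleophilic phloroglucinol, in excess to suppress double arylation and self-condensation, attacks the cation anti to the 3-benzyloxy group in a Friedel–Crafts alkylation, which should give the 4α (3,4-trans) adduct with no regiochemical ambiguity.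

Step 12
Reactants: 18 4α-(2,4,6-trihydroxyphenyl)-penta-O-benzylcatechin
Product: 19 para-O-triisopropylsilyl ether of 18
Conditions: i-Pr3SiCl (1.05 equiv), imidazole, DMF, 0 °C
Reagents that add atoms: chlorotriisopropylsilane CC(C)[Si](Cl)(C(C)C)C(C)C
Why: The two hydroxyls ortho to the bulky flavan-4-yl group are shielded, so one equivalent of the hindered silyl chloride should silylate only the para hydroxyl.

Step 13
Reactants: 19 para-O-triisopropylsilyl ether of 18
Product: 20 ortho,ortho'-di-O-benzyl para-O-silyl ether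
Conditions: BnBr, K2CO3, n-Bu4NI (cat.), DMF, rt → 40 °C
Reagents that add atoms: benzyl bromide BrCc1ccccc1
Why: Williamson benzylation of the two remaining phenols under carbonate conditions that an aryl triisopropylsilyl ether tolerates.

Step 14
Reactants: 20 ortho,ortho'-di-O-benzyl para-O-silyl ether
Product: 21 unit A phenol, 3,5-bis(benzyloxy)-4-(penta-O-benzylcatechin-4α-yl)phenol
Conditions: n-Bu4NF, AcOH, THF, 0 °C
Reagents that add atoms: none
Why: Fluoride cleaves the aryl silyl ether under buffered conditions that leave the benzyl ethers and the C4–aryl bond untouched, releasing the phenol whose hydroxyl is para to the carbon bearing unit A.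

Step 15
Reactants: 12 C–D erythro epoxy alcohol; 21 unit A phenol
Product: 22 threo epoxy aryl ether (key-step precursor), (1R,2R,3S), trans-oxirane
Conditions: PPh3, DIAD, toluene, 0 °C → rt
Reagents that add atoms: none
Why: Mitsunobu etherification: the alkoxyphosphonium ion of the secondary carbinol is displaced by the phenoxide of 21 in an SN2 process with inversion, turning the erythro (1S) alcohol into the threo (1R) aryl ether, while the oxirane is a spectator under these near-neutral conditions.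

Step 16
Reactants: 22 threo epoxy aryl ether
Product: 23 nonadeca-O-benzyl tetramer with free 3-OH on unit B
Conditions: BF3·OEt2 (0.3 equiv), CH2Cl2 (high dilution), −78 °C
Reagents that add atoms: none
Why: BF3 coordinates the oxirane oxygen and loosens the C4–O bond, which is benzylic to the 5,7-dioxygenated benzo ring of unit C, and a carbon of the aryl ether that is ortho to O1 and ortho/para to the two benzyloxy groups attacks C4 from the face opposite the departing oxygen, rearomatisation then giving the chroman-3-ol with its 3-OH free. The closest known reaction type is the Lewis-acid-mediated intramolecular Friedel–Crafts epoxide–arene cyclisation of aryl 3-arylglycidyl ethers to trans-4-arylchroman-3-ols. The pyran ring of unit B closes in the 6-endo mode (attack at the distal oxirane carbon), preferred over 5-exo because only C4 has benzylic stabilisation. C4 is the one new stereocentre and is set by inversion of the trans-epoxide, giving the 3,4-trans (4β) bond, while C2 and C3 are carried over from 22; should the opening become cationic, approach anti to the C3 oxygen leads to the same isomer. The regiochemistry needed, unit A at C6, is secured by the local symmetry of the aryl ether, whose two carbons ortho to O1 are equivalent because the carbon bearing unit A is para to O1. Low temperature and a substoichiometric amount of Lewis acid should keep the interflavan bonds, the benzyl ethers and the benzylic C2–O1 ether intact.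

Step 17
Reactants: 23 nonadeca-O-benzyl tetramer
Product: 24 target, CNP0228086.1
Conditions: H2 (1 atm), Pd(OH)2/C, THF/MeOH/H2O, rt
Reagents that add atoms: none
Why: Hydrogenolysis over Pd(OH)2/C cleaves only the nineteen benzylic C–O bonds of the protecting groups and should leave the interflavan bonds and all eleven stereocentres untouched.

Compound list
1 | (−)-epicatechin | Oc1cc(O)c2c(c1)O[C@H](c1ccc(O)c(O)c1)[C@H](O)C2 | starting material
2 | 5,7,3',4'-tetra-O-benzylepicatechin (3-OH free) | c9ccccc9COc1cc(OCc9ccccc9)c2c(c1)O[C@H](c1ccc(OCc9ccccc9)c(OCc9ccccc9)c1)[C@H](O)C2 | intermediate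
3 | 3,5,7,3',4'-penta-O-benzyl-(−)-epicatechin | c9ccccc9COc1cc(OCc9ccccc9)c2c(c1)O[C@H](c1ccc(OCc9ccccc9)c(OCc9ccccc9)c1)[C@H](OCc9ccccc9)C2 | intermediate
4 | 4β-(2-ethoxyethoxy)-penta-O-benzylepicatechin (C4 ether trans to the 3-OBn) | c9ccccc9COc1cc(OCc9ccccc9)c2c(c1)O[C@H](c1ccc(OCc9ccccc9)c(OCc9ccccc9)c1)[C@H](OCc9ccccc9)[C@H]2OCCOCC | intermediate
5 | 8-bromo-4β-(2-ethoxyethoxy)-penta-O-benzylepicatechin | c9ccccc9COc1cc(OCc9ccccc9)c2c(c1Br)O[C@H](c1ccc(OCc9ccccc9)c(OCc9ccccc9)c1)[C@H](OCc9ccccc9)[C@H]2OCCOCC | intermediate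
6 | C–D bromide: 8-bromo-penta-O-benzylepicatechin-(4β→8)-penta-O-benzylepicatechin | c9ccccc9COc1cc(OCc9ccccc9)c2c(c1Br)O[C@H](c1ccc(OCc9ccccc9)c(OCc9ccccc9)c1)[C@H](OCc9ccccc9)[C@H]2c1c(OCc9ccccc9)cc(OCc9ccccc9)c3c1O[C@H](c1ccc(OCc9ccccc9)c(OCc9ccccc9)c1)[C@H](OCc9ccccc9)C3 | intermediate
7 | C8-lithio C–D dimer (aryllithium from 6) | c9ccccc9COc1cc(OCc9ccccc9)c2c(c1[Li])O[C@H](c1ccc(OCc9ccccc9)c(OCc9ccccc9)c1)[C@H](OCc9ccccc9)[C@H]2c1c(OCc9ccccc9)cc(OCc9ccccc9)c3c1O[C@H](c1ccc(OCc9ccccc9)c(OCc9ccccc9)c1)[C@H](OCc9ccccc9)C3 | intermediate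
8 | C–D aldehyde: 8-formyl-penta-O-benzylepicatechin-(4β→8)-penta-O-benzylepicatechin | c9ccccc9COc1cc(OCc9ccccc9)c2c(c1C=O)O[C@H](c1ccc(OCc9ccccc9)c(OCc9ccccc9)c1)[C@H](OCc9ccccc9)[C@H]2c1c(OCc9ccccc9)cc(OCc9ccccc9)c3c1O[C@H](c1ccc(OCc9ccccc9)c(OCc9ccccc9)c1)[C@H](OCc9ccccc9)C3 | intermediate
9 | 3',4'-bis(benzyloxy)acetophenone | CC(=O)c1ccc(OCc9ccccc9)c(OCc9ccccc9)c1 | starting material
10 | C–D chalcone: (E)-enone joining C8 of unit C to the 3,4-bis(benzyloxy)benzoyl group | c9ccccc9COc1cc(OCc9ccccc9)c2c(c1/C=C/C(=O)c4ccc(OCc9ccccc9)c(OCc9ccccc9)c4)O[C@H](c1ccc(OCc9ccccc9)c(OCc9ccccc9)c1)[C@H](OCc9ccccc9)[C@H]2c1c(OCc9ccccc9)cc(OCc9ccccc9)c3c1O[C@H](c1ccc(OCc9ccccc9)c(OCc9ccccc9)c1)[C@H](OCc9ccccc9)C3 | intermediate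
11 | C–D epoxy ketone: (2R,3S)-trans-2,3-epoxy-1-[3,4-bis(benzyloxy)phenyl]propan-1-one carrying C8 of unit C at C3 | c9ccccc9COc1cc(OCc9ccccc9)c2c(c1[C@@H]4O[C@H]4C(=O)c5ccc(OCc9ccccc9)c(OCc9ccccc9)c5)O[C@H](c1ccc(OCc9ccccc9)c(OCc9ccccc9)c1)[C@H](OCc9ccccc9)[C@H]2c1c(OCc9ccccc9)cc(OCc9ccccc9)c3c1O[C@H](c1ccc(OCc9ccccc9)c(OCc9ccccc9)c1)[C@H](OCc9ccccc9)C3 | intermediate
12 | C–D erythro epoxy alcohol: (1S,2S,3S)-1-[3,4-bis(benzyloxy)phenyl]-2,3-epoxypropan-1-ol carrying C8 of unit C at C3, trans-oxirane | c9ccccc9COc1cc(OCc9ccccc9)c2c(c1[C@@H]4O[C@H]4[C@@H](O)c5ccc(OCc9ccccc9)c(OCc9ccccc9)c5)O[C@H](c1ccc(OCc9ccccc9)c(OCc9ccccc9)c1)[C@H](OCc9ccccc9)[C@H]2c1c(OCc9ccccc9)cc(OCc9ccccc9)c3c1O[C@H](c1ccc(OCc9ccccc9)c(OCc9ccccc9)c1)[C@H](OCc9ccccc9)C3 | intermediate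
13 | (+)-catechin | Oc1cc(O)c2c(c1)O[C@H](c1ccc(O)c(O)c1)[C@@H](O)C2 | starting material
14 | 5,7,3',4'-tetra-O-benzylcatechin (3-OH free) | c9ccccc9COc1cc(OCc9ccccc9)c2c(c1)O[C@H](c1ccc(OCc9ccccc9)c(OCc9ccccc9)c1)[C@@H](O)C2 | intermediate
15 | 3,5,7,3',4'-penta-O-benzyl-(+)-catechin | c9ccccc9COc1cc(OCc9ccccc9)c2c(c1)O[C@H](c1ccc(OCc9ccccc9)c(OCc9ccccc9)c1)[C@@H](OCc9ccccc9)C2 | intermediate
16 | 4β-(2-ethoxyethoxy)-penta-O-benzylcatechin (C4 ether cis to the 3-OBn) | c9ccccc9COc1cc(OCc9ccccc9)c2c(c1)O[C@H](c1ccc(OCc9ccccc9)c(OCc9ccccc9)c1)[C@@H](OCc9ccccc9)[C@H]2OCCOCC | intermediate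
17 | phloroglucinol | Oc1cc(O)cc(O)c1 | starting material
18 | 4α-(2,4,6-trihydroxyphenyl)-penta-O-benzylcatechin (3,4-trans) | c9ccccc9COc1cc(OCc9ccccc9)c2c(c1)O[C@H](c1ccc(OCc9ccccc9)c(OCc9ccccc9)c1)[C@@H](OCc9ccccc9)[C@@H]2c1c(O)cc(O)cc1O | intermediate
19 | para-O-triisopropylsilyl ether of 18 (both ortho hydroxyls free) | c9ccccc9COc1cc(OCc9ccccc9)c2c(c1)O[C@H](c1ccc(OCc9ccccc9)c(OCc9ccccc9)c1)[C@@H](OCc9ccccc9)[C@@H]2c1c(O)cc(O[Si](C(C)C)(C(C)C)C(C)C)cc1O | intermediate
20 | ortho,ortho'-di-O-benzyl para-O-triisopropylsilyl ether | c9ccccc9COc1cc(OCc9ccccc9)c2c(c1)O[C@H](c1ccc(OCc9ccccc9)c(OCc9ccccc9)c1)[C@@H](OCc9ccccc9)[C@@H]2c1c(OCc9ccccc9)cc(O[Si](C(C)C)(C(C)C)C(C)C)cc1OCc9ccccc9 | intermediate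
21 | unit A phenol: 3,5-bis(benzyloxy)-4-(penta-O-benzylcatechin-4α-yl)phenol | c9ccccc9COc1cc(OCc9ccccc9)c2c(c1)O[C@H](c1ccc(OCc9ccccc9)c(OCc9ccccc9)c1)[C@@H](OCc9ccccc9)[C@@H]2c1c(OCc9ccccc9)cc(O)cc1OCc9ccccc9 | intermediate
22 | threo epoxy aryl ether (key-step precursor): ether of phenol 21 with the (1R)-carbinol carbon of the (1R,2R,3S)-trans-epoxide attached to C8 of unit C | c9ccccc9COc1cc(OCc9ccccc9)c2c(c1)O[C@H](c1ccc(OCc9ccccc9)c(OCc9ccccc9)c1)[C@@H](OCc9ccccc9)[C@@H]2c1c(OCc9ccccc9)cc(cc1OCc9ccccc9)O[C@H](c1ccc(OCc9ccccc9)c(OCc9ccccc9)c1)[C@@H]4O[C@H]4c1c(OCc9ccccc9)cc(OCc9ccccc9)c3c1O[C@H](c1ccc(OCc9ccccc9)c(OCc9ccccc9)c1)[C@H](OCc9ccccc9)[C@H]3c1c(OCc9ccccc9)cc(OCc9ccccc9)c3c1O[C@H](c1ccc(OCc9ccccc9)c(OCc9ccccc9)c1)[C@H](OCc9ccccc9)C3 | intermediate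
23 | nonadeca-O-benzyl derivative of the target with free 3-OH on unit B (unit B 2,3-cis, 3,4-trans) | c9ccccc9COc1cc(OCc9ccccc9)c2c(c1)O[C@H](c1ccc(OCc9ccccc9)c(OCc9ccccc9)c1)[C@@H](OCc9ccccc9)[C@@H]2c1c(OCc9ccccc9)cc2c(c1OCc9ccccc9)[C@H](c1c(OCc9ccccc9)cc(OCc9ccccc9)c3c1O[C@H](c1ccc(OCc9ccccc9)c(OCc9ccccc9)c1)[C@H](OCc9ccccc9)[C@H]3c1c(OCc9ccccc9)cc(OCc9ccccc9)c3c1O[C@H](c1ccc(OCc9ccccc9)c(OCc9ccccc9)c1)[C@H](OCc9ccccc9)C3)[C@@H](O)[C@@H](c1ccc(OCc9ccccc9)c(OCc9ccccc9)c1)O2 | intermediate
24 | CNP0228086.1 | Oc1cc(O)c2c(c1)O[C@H](c1ccc(O)c(O)c1)[C@@H](O)[C@@H]2c1c(O)cc2c(c1O)[C@H](c1c(O)cc(O)c3c1O[C@H](c1ccc(O)c(O)c1)[C@H](O)[C@H]3c1c(O)cc(O)c3c1O[C@H](c1ccc(O)c(O)c1)[C@H](O)C3)[C@@H](O)[C@@H](c1ccc(O)c(O)c1)O2 | target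

Total step count: 17. Longest linear sequence: 11 steps (steps 1–8, then 15–17, from (−)-epicatechin); the unit A branch (steps 9–14) has 6 steps.

Steps most likely to fail

1. The key step (step 16). The Lewis-acid-bound oxirane may isomerise by 1,2-hydride shift to the C3 ketone, or its ring-opened C4 cation may be intercepted by another molecule, before the crowded aryl ether carbon reaches C4. The fallback replaces direct epoxide activation by a two-stage ionisation and sets out from 22. Buffered alcoholysis of the oxirane at the benzylic C4 (2-ethoxyethanol as co-solvent, pyridinium p-toluenesulfonate cat., THF, 0 °C) should give the 4-(2-ethoxyethoxy)-3-ol F1, a flavan-type C4 donor of the kind used in steps 4 and 11, whose C4 configuration is immaterial. Me3SiOTf (cat.) in CH2Cl2 at −78 °C would then generate the C4 cation without a strained ring. Intramolecular Friedel–Crafts attack by the same aryl ether carbon, anti to the C3 hydroxyl, should close the pyran ring, and the route is rejoined at 23.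

2. The Mitsunobu etherification (step 15). Bimolecular displacement at a hindered, electron-rich benzylic carbinol is slow, so ionisation of the alkoxyphosphonium ion (loss of clean inversion at C2), elimination or alkylation of the hydrazide can compete. The fallback inverts the order in which ring B is assembled and sets out from 12 and 21. With BF3·OEt2 in CH2Cl2 at −78 °C a carbon ortho to the free hydroxyl of 21 (both are equivalent) should open the oxirane of 12 at C4 with inversion, giving the phenol diol F2, which already holds the C4–C4a bond. An intramolecular Mitsunobu etherification (PPh3, DIAD, THF, 0 °C) would then close the pyran ring by attack of the phenol oxygen on the benzylic C2 carbinol with inversion. This six-membered closure is far faster than the intermolecular reaction and is the established route from 1,3-diarylpropane-1,2-diols to flavan-3-ols; the route is rejoined at 23.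

3. The asymmetric epoxidation (step 7). Hydroperoxide addition to a doubly ortho-substituted, electron-rich enone may be slow on the polymeric catalyst, or face selection may be poor because the bulky C–D dimer cannot dock on the polypeptide. The fallback changes from nucleophilic to hydroxyl-directed epoxidation and sets out from 10. Corey–Bakshi–Shibata reduction (BH3·SMe2, THF, −30 °C) should give the (R)-allylic alcohol F3. The 2-methyl-CBS-oxazaborolidine antipode is chosen for the R carbinol: which one depends on whether the styryl arm acts as the larger group, to be fixed on a model chalcone. Sharpless asymmetric epoxidation (Ti(OiPr)4, L-(+)-diisopropyl tartrate, t-BuOOH, 4 Å molecular sieves, CH2Cl2, −20 °C), matched for this carbinol configuration and erythro-selective, would then deliver 12; this path bypasses 11 and rejoins the route at 12.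

Further compounds
F1 | step 16 | 4-(2-ethoxyethoxy)-3-ol from benzylic alcoholysis of the oxirane of 22 (C2 and C3 as in 22, C4 ether from anti opening) | c9ccccc9COc1cc(OCc9ccccc9)c2c(c1)O[C@H](c1ccc(OCc9ccccc9)c(OCc9ccccc9)c1)[C@@H](OCc9ccccc9)[C@@H]2c1c(OCc9ccccc9)cc(cc1OCc9ccccc9)O[C@H](c1ccc(OCc9ccccc9)c(OCc9ccccc9)c1)[C@H](O)[C@H](OCCOCC)c1c(OCc9ccccc9)cc(OCc9ccccc9)c3c1O[C@H](c1ccc(OCc9ccccc9)c(OCc9ccccc9)c1)[C@H](OCc9ccccc9)[C@H]3c1c(OCc9ccccc9)cc(OCc9ccccc9)c3c1O[C@H](c1ccc(OCc9ccccc9)c(OCc9ccccc9)c1)[C@H](OCc9ccccc9)C3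
F2 | step 15 | phenol diol from C-arylation of 12 by 21 at C4 (C4–C4a bond of unit B formed, O1–C2 bond open, C2 carbinol still S) | c9ccccc9COc1cc(OCc9ccccc9)c2c(c1)O[C@H](c1ccc(OCc9ccccc9)c(OCc9ccccc9)c1)[C@@H](OCc9ccccc9)[C@@H]2c1c(OCc9ccccc9)cc(O)c(c1OCc9ccccc9)[C@H](c1c(OCc9ccccc9)cc(OCc9ccccc9)c3c1O[C@H](c1ccc(OCc9ccccc9)c(OCc9ccccc9)c1)[C@H](OCc9ccccc9)[C@H]3c1c(OCc9ccccc9)cc(OCc9ccccc9)c3c1O[C@H](c1ccc(OCc9ccccc9)c(OCc9ccccc9)c1)[C@H](OCc9ccccc9)C3)[C@@H](O)[C@@H](O)c1ccc(OCc9ccccc9)c(OCc9ccccc9)c1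
F3 | step 7 | (R,E)-allylic alcohol from carbonyl reduction of chalcone 10 | c9ccccc9COc1cc(OCc9ccccc9)c2c(c1/C=C/[C@@H](O)c4ccc(OCc9ccccc9)c(OCc9ccccc9)c4)O[C@H](c1ccc(OCc9ccccc9)c(OCc9ccccc9)c1)[C@H](OCc9ccccc9)[C@H]2c1c(OCc9ccccc9)cc(OCc9ccccc9)c3c1O[C@H](c1ccc(OCc9ccccc9)c(OCc9ccccc9)c1)[C@H](OCc9ccccc9)C3
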